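**Retrosynthetic overview**
1. Target triacid ⇐ its trimethyl ester ⇐ tricyclic keto alkyne: ring D closes last, by ketyl–alkyne cyclisation C13→C16.
2. Keto alkyne ⇐ enone malonate: ring B by intramolecular Michael addition C6→C8 (quaternary C8, B/C cis).
3. Enone malonate ⇐ allyl ester of a ring A acid with a ring C allylic alcohol: the key step is an Ireland–Claisen union that makes C9–C10, quaternary C10 and C9 in one event. This replaces the usual hydrofluorene-first logic (Diels–Alder or ring contraction, then the bicyclooctane).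
4. Ring A acid ⇐ meso anhydride ⇐ all-cis hydrogenation of an aryl malonate; ring C alcohol ⇐ microbial cis-diol of bromobenzene (source of the C9 chirality).
5. Ring order: A and C preformed, then B, then D; the C4 methyl enters late, steered by the C20 ester and the C5 side chain.

Assumption: gibberellane atom numbers (C1–C20) are used for every intermediate, and the four starting materials (the bromo diacid, dimethyl malonate, the bromobenzene cis-diol and the silylated propargyl bromide) are bought.

**Route**

Step 1
Reactants: 1 2-bromobenzene-1,3-dicarboxylic acid; 2 dimethyl propanedioate (dimethyl malonate)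
Product: 3 2-(1,3-dimethoxy-1,3-dioxopropan-2-yl)benzene-1,3-dicarboxylic acid
Conditions: NaH, CuBr (10 mol %), 2 as solvent, 80 °C; then 1 M HCl
Reagents that add atoms: none
Why: Hurtley reaction, a copper-catalysed arylation of the malonate anion helped by the two ortho carboxylates that hold copper next to the C–Br bond; no stereocentre is formed.

Step 2
Reactants: 3 2-(1,3-dimethoxy-1,3-dioxopropan-2-yl)benzene-1,3-dicarboxylic acid
Product: 4 all-cis-2-(1,3-dimethoxy-1,3-dioxopropan-2-yl)cyclohexane-1,3-dicarboxylic acid (meso)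
Conditions: H2 (70 bar), 5 % Rh on Al2O3, AcOH, 60 °C
Reagents that add atoms: none
Why: heterogeneous arene hydrogenation delivers all six hydrogens from the catalyst face, so the three ring substituents (future C19, C6, C20) end up cis in a meso compound.

Step 3
Reactants: 4 all-cis diacid
Product: 5 dimethyl 2-[(1R,5S)-2,4-dioxo-3-oxabicyclo[3.3.1]nonan-9-yl]propanedioate (meso bridged anhydride)
Conditions: Ac2O, 100 °C; evaporate
Reagents that add atoms: none
Why: cyclodehydration to the six-membered anhydride, possible because the cis-1,3-carboxyl groups can both go axial while the malonyl group stays equatorial; stereocentres are untouched.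

Step 4
Reactants: 5 meso anhydride
Product: 6 (1S,2S,3R)-2-(1,3-dimethoxy-1,3-dioxopropan-2-yl)-3-(methoxycarbonyl)cyclohexane-1-carboxylic acid
Conditions: MeOH (10 equiv), the anthraquinone-1,4-diyl diether (DHQ)2AQN or (DHQD)2AQN (15 mol %, pseudo-enantiomer chosen for (1S,2S,3R)-6), Et2O, −25 °C
Reagents that add atoms: methanol, CO
Why: cinchona-alkaloid-catalysed desymmetrising alcoholysis of a meso anhydride, in which the catalyst selects one of the two enantiotopic carbonyls and so fixes C5 in the absolute sense (methyl ester at the future C19, free acid at C20); which of the two catalysts gives this sense of induction is settled in a first screen.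

Step 5
Reactants: 7 (1S,2S)-3-bromocyclohexa-3,5-diene-1,2-diol
Product: 8 (1S,2S)-3-bromocyclohex-3-ene-1,2-diol
Conditions: KO2C–N=N–CO2K, AcOH, MeOH, 0 °C
Reagents that add atoms: none
Why: diimide reduction (concerted syn hydrogen transfer) takes the disubstituted alkene and leaves the more hindered vinyl bromide; the two carbinol centres (future C13, C14) are untouched.

Step 6
Reactants: 8 (1S,2S)-3-bromocyclohex-3-ene-1,2-diol
Product: 9 (1S,6S)-2-bromo-6-[(tert-butyldimethylsilyl)oxy]cyclohex-2-en-1-ol
Conditions: TBSCl (1.05 equiv), imidazole, DMF, −10 °C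
Reagents that add atoms: tert-butyldimethylsilyl chloride, CC(C)(C)[Si](C)(C)Cl
Why: monosilylation under steric control, the hydroxyl remote from the vinyl bromide (future C13–OH) reacting first and leaving the allylic C14–OH free.

Step 7
Reactants: 9 (1S,6S)-2-bromo-6-[(tert-butyldimethylsilyl)oxy]cyclohex-2-en-1-ol; 10 3-bromo-1-(trimethylsilyl)prop-1-yne
Product: 12 (1R,6S)-6-[(tert-butyldimethylsilyl)oxy]-2-[3-(trimethylsilyl)prop-2-yn-1-yl]cyclohex-2-en-1-ol, via dilithio species 11 (not isolated)
Conditions: n-BuLi (1.0 equiv) then t-BuLi (2.1 equiv), Et2O, −78 °C; CuBr·SMe2 (10 mol %), 10, −78 → −20 °C; H2O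
Reagents that add atoms: none
Why: bromine–lithium exchange on the lithium alkoxide gives a vinyllithium that is alkylated under copper catalysis, the silyl group on the alkyne terminus blocking SN2' attack so that the skipped enyne (C8–C15 bond) forms; stereocentres are untouched.

Step 8
Reactants: 6 ring A acid; 12 ring C alcohol
Product: 13 ester of 6 (through the C20 carboxyl) and 12 (through O-14)
Conditions: DCC, DMAP, CH2Cl2, 0 → 25 °C
Reagents that add atoms: none
Why: Steglich esterification, which does not break the C14–O bond and so keeps C14; the diastereomer formed from the minor enantiomer of 6 is removed here by chromatography.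

Step 9
Reactants: 13 allyl ester
Product: 17 C9–C10-linked tetramethyl ester (C4 epimers), via tris-silyl ketene acetal 14 (not isolated), via rearranged silyl ester 15 (not isolated), via crude C20 acid 16 (not isolated)
Conditions: LDA (4.5 equiv), TMSCl, THF, −78 → 55 °C; 1 M HCl; then TMSCHN2, MeOH–toluene, 0 °C
Reagents that add atoms: trimethylsilyldiazomethane, C[Si](C)(C)C=[N+]=[N-]
Why: Ireland–Claisen rearrangement, in which all three acidic sites are silylated but only the allyl ketene acetal can rearrange; the C9–C10 bond forms on the ring C face that carried the ester oxygen (suprafacial 1,3-chirality transfer sets C9) and on the C10 face opposite the C5 side chain, which is held axial by allylic 1,3-strain (sets quaternary C10, C20 cis to C6), while C4 is scrambled until step 10 and the acid is then O-methylated.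

Step 10
Reactants: 17 tetramethyl ester (C4 epimers)
Product: 18 C4-methylated tetramethyl ester (C4, C5, C9, C10 as in the target)
Conditions: LDA (2.3 equiv), THF, −78 → −40 °C; MeI (1.1 equiv), −78 °C; H2O
Reagents that add atoms: iodomethane, CI
Why: dianion alkylation, the malonate being deprotonated first and staying inert while the more reactive C4 ester enolate takes MeI on the face away from both the C20 ester and the C5 side chain, so the C19 ester ends up cis to C20 (quaternary C4).

Step 11
Reactants: 18 C4-methylated tetramethyl ester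
Product: 19 allylic alcohol carrying a free terminal alkyne
Conditions: TBAF, AcOH, THF, 25 °C
Reagents that add atoms: none
Why: fluoride cleaves the O–Si and the alkynyl C–Si bonds in one operation, and the acetic acid buffer protects the esters and keeps the malonate protonated.

Step 12
Reactants: 19 allylic alcohol
Product: 20 enone (C13 ketone, C14=C8 alkene) carrying the C5 malonate and the C8 propargyl group
Conditions: Dess–Martin periodinane, CH2Cl2, 0 → 25 °C
Reagents that add atoms: none
Why: Dess–Martin oxidation of the allylic alcohol gives the conjugated enone and erases the C13 carbinol centre, which is no longer needed.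

Step 13
Reactants: 20 enone malonate
Product: 21 tricyclic keto tetraester (rings A, B, C; geminal diester at C6; propargyl on quaternary C8)
Conditions: Cs2CO3 (0.3 equiv), MeCN, 0 → 25 °C
Reagents that add atoms: none
Why: intramolecular Michael addition (5-exo-trig) of the malonate to the β,β-disubstituted enone, in which the C9-anchored tether reaches C8 only on the face syn to the C9–C10 bond, so the propargyl group ends up anti to C10 (cis B/C fusion, C8 as in the target), the trans A/B fusion being preset by the trans relation of C9 and C6 on ring A.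

Step 14
Reactants: 21 tricyclic keto tetraester
Product: 23 tricyclic keto triester (natural C6 configuration), via C6-epimer mixture 22 (not isolated)
Conditions: LiCl, H2O, DMSO, 150 °C; then NaOMe (0.2 equiv), MeOH, 25 °C
Reagents that add atoms: none
Why: Krapcho dealkoxycarbonylation removes one ester of the geminal pair, and base equilibration through the ester enolate funnels the C6 epimers to the more stable β-ester, which is trans to C4 and on the face away from C19, C20 and C14 (the natural C6 configuration).

Step 15
Reactants: 23 keto triester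
Product: 24 trimethyl ester of the target gibberellin
Conditions: SmI2 (3 equiv), HMPA, t-BuOH, THF, 0 °C
Reagents that add atoms: none
Why: samarium-ketyl–alkyne 5-exo-dig radical cyclisation closes ring D and gives the 13-hydroxy-16-methylene unit directly; C15 on C8 can bridge to C13 from one side only, so C13 is fixed by the ring system, and the esters are inert to SmI2.

Step 16
Reactants: 24 trimethyl ester of the target gibberellin
Product: 25 ent-13-hydroxygibberell-16-ene-7,19,20-trioic acid (the target gibberellin)
Conditions: n-PrSH, n-BuLi (gives n-PrSLi), HMPA, 25 → 50 °C; then 1 M HCl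
Reagents that add atoms: none
Why: SN2 demethylation by thiolate attacks the unhindered O-methyl carbons and so frees the hindered C19 and C20 acids and C7 without touching the tertiary allylic alcohol, the exocyclic alkene or any stereocentre.

**Compound list**
1 | 2-bromobenzene-1,3-dicarboxylic acid | OC(=O)c1cccc(C(=O)O)c1Br | starting material
2 | dimethyl propanedioate | COC(=O)CC(=O)OC | starting material
3 | 2-(1,3-dimethoxy-1,3-dioxopropan-2-yl)benzene-1,3-dicarboxylic acid | COC(=O)C(C(=O)OC)c1c(C(=O)O)cccc1C(=O)O | intermediate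
4 | all-cis-2-(1,3-dimethoxy-1,3-dioxopropan-2-yl)cyclohexane-1,3-dicarboxylic acid (meso) | OC(=O)[C@H]1CCC[C@@H](C(=O)O)[C@H]1C(C(=O)OC)C(=O)OC | intermediate
5 | dimethyl 2-[(1R,5S)-2,4-dioxo-3-oxabicyclo[3.3.1]nonan-9-yl]propanedioate (meso; malonyl group cis to both carbonyl-bearing bonds) | O=C1OC(=O)[C@@H]2CCC[C@H]1[C@@H]2C(C(=O)OC)C(=O)OC | intermediate
6 | (1S,2S,3R)-2-(1,3-dimethoxy-1,3-dioxopropan-2-yl)-3-(methoxycarbonyl)cyclohexane-1-carboxylic acid | OC(=O)[C@H]1CCC[C@@H](C(=O)OC)[C@H]1C(C(=O)OC)C(=O)OC | intermediate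
7 | (1S,2S)-3-bromocyclohexa-3,5-diene-1,2-diol | C1=C[C@H](O)[C@H](O)C(Br)=C1 | starting material
8 | (1S,2S)-3-bromocyclohex-3-ene-1,2-diol | C1C[C@H](O)[C@H](O)C(Br)=C1 | intermediate
9 | (1S,6S)-2-bromo-6-[(tert-butyldimethylsilyl)oxy]cyclohex-2-en-1-ol | C1C[C@H](O[Si](C)(C)C(C)(C)C)[C@H](O)C(Br)=C1 | intermediate
10 | 3-bromo-1-(trimethylsilyl)prop-1-yne | C[Si](C)(C)C#CCBr | starting material
11 | O,C-dilithio derivative of 9 (lithium alkoxide at O-14, vinyllithium at C8) | C1C[C@H](O[Si](C)(C)C(C)(C)C)[C@H](O[Li])C([Li])=C1 | intermediate (not isolated)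
12 | (1R,6S)-6-[(tert-butyldimethylsilyl)oxy]-2-[3-(trimethylsilyl)prop-2-yn-1-yl]cyclohex-2-en-1-ol | C1C[C@H](O[Si](C)(C)C(C)(C)C)[C@H](O)C(CC#C[Si](C)(C)C)=C1 | intermediate
13 | ester of acid 6 (C20 carboxyl) and alcohol 12 (O-14); stereocentres as in 6 and 12 | C1C[C@H](O[Si](C)(C)C(C)(C)C)[C@H](OC(=O)[C@H]2CCC[C@@H](C(=O)OC)[C@H]2C(C(=O)OC)C(=O)OC)C(CC#C[Si](C)(C)C)=C1 | intermediate
14 | tris(trimethylsilyl) ketene acetal of 13 (enolised at C10, C4 and C6) | C1C[C@H](O[Si](C)(C)C(C)(C)C)[C@H](OC(O[Si](C)(C)C)=C2CCCC(=C(OC)O[Si](C)(C)C)[C@H]2C(C(=O)OC)=C(OC)O[Si](C)(C)C)C(CC#C[Si](C)(C)C)=C1 | intermediate (not isolated)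
15 | rearranged species: C9–C10 bonded, trimethylsilyl ester at C20, silyl ketene acetals at C4 and C6 | C[Si](C)(C)C#CCC1=C[C@@H](O[Si](C)(C)C(C)(C)C)CC[C@H]1[C@]2(C(=O)O[Si](C)(C)C)CCCC(=C(OC)O[Si](C)(C)C)[C@H]2C(C(=O)OC)=C(OC)O[Si](C)(C)C | intermediate (not isolated)
16 | 1-{4-[(tert-butyldimethylsilyl)oxy]-2-[3-(trimethylsilyl)prop-2-yn-1-yl]cyclohex-2-en-1-yl}-2-(1,3-dimethoxy-1,3-dioxopropan-2-yl)-3-(methoxycarbonyl)cyclohexane-1-carboxylic acid (C5, C9, C10 as in the target; C4 both epimers) | C[Si](C)(C)C#CCC1=C[C@@H](O[Si](C)(C)C(C)(C)C)CC[C@H]1[C@]2(C(=O)O)CCCC(C(=O)OC)[C@H]2C(C(=O)OC)C(=O)OC | intermediate (not isolated)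
17 | methyl ester of 16 (tetramethyl ester; C4 both epimers) | C[Si](C)(C)C#CCC1=C[C@@H](O[Si](C)(C)C(C)(C)C)CC[C@H]1[C@]2(C(=O)OC)CCCC(C(=O)OC)[C@H]2C(C(=O)OC)C(=O)OC | intermediate
18 | 17 carrying a methyl group at C4 (C19 ester cis to the C20 ester and to C6; C4, C5, C9, C10 as in the target) | C[Si](C)(C)C#CCC1=C[C@@H](O[Si](C)(C)C(C)(C)C)CC[C@H]1[C@]2(C(=O)OC)CCC[C@@](C)(C(=O)OC)[C@H]2C(C(=O)OC)C(=O)OC | intermediate
19 | desilylated 18: C13 allylic alcohol, prop-2-ynyl group on C8 | C#CCC1=C[C@@H](O)CC[C@H]1[C@]2(C(=O)OC)CCC[C@@](C)(C(=O)OC)[C@H]2C(C(=O)OC)C(=O)OC | intermediate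
20 | enone: C13 ketone conjugated to C14=C8; ring A tetraester attached at C9 | C#CCC1=CC(=O)CC[C@H]1[C@]2(C(=O)OC)CCC[C@@](C)(C(=O)OC)[C@H]2C(C(=O)OC)C(=O)OC | intermediate
21 | tricyclic keto tetraester: rings A, B, C closed, C6 geminal diester, prop-2-ynyl on C8, C13 ketone (C4, C5, C8, C9, C10 as in the target) | C#CC[C@]23CC(=O)CC[C@H]2[C@]1(C(=O)OC)CCC[C@@](C)(C(=O)OC)[C@H]1C3(C(=O)OC)C(=O)OC | intermediate
22 | tricyclic keto triester, both C6 epimers | C#CC[C@]23CC(=O)CC[C@H]2[C@]1(C(=O)OC)CCC[C@@](C)(C(=O)OC)[C@H]1C3C(=O)OC | intermediate (not isolated)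
23 | tricyclic keto triester, C6 as in the target (β-ester) | C#CC[C@]23CC(=O)CC[C@H]2[C@]1(C(=O)OC)CCC[C@@](C)(C(=O)OC)[C@H]1[C@@H]3C(=O)OC | intermediate
24 | trimethyl ester of the target gibberellin (trimethyl ent-13-hydroxygibberell-16-ene-7,19,20-trioate) | C=C1C[C@]23C[C@@]1(O)CC[C@H]2[C@]1(C(=O)OC)CCC[C@@](C)(C(=O)OC)[C@H]1[C@@H]3C(=O)OC | intermediate
25 | ent-13-hydroxygibberell-16-ene-7,19,20-trioic acid (the target gibberellin) | C=C1C[C@]23C[C@@]1(O)CC[C@H]2[C@]1(C(=O)O)CCC[C@@](C)(C(=O)O)[C@H]1[C@@H]3C(=O)O | target

**Totals and risks**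
Total step count: 16. Longest linear sequence: 13 steps (steps 1–4, then 8–16); the ring C branch is steps 5–7.

The three steps most likely to fail, in route order (step 9 is the riskiest of the three):

Step 4 (catalytic desymmetrisation). The enantioselectivity for this bridged, glutaric-type anhydride is untested. The fallback sets out from 5 (together with 12) and comes back at 13, replacing steps 4 and 8. Alcohol 12 opens the meso anhydride without a chiral catalyst (DMAP, Et3N, CH2Cl2), giving two diastereomeric half esters that are separable on silica. The wanted one, the C20 ester C19 acid half ester F1, is methylated by TMSCHN2 to give 13.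

Step 7 (vinyl anion propargylation). SN2' attack giving an allene, or silyl migration to the neighbouring alkoxide, could spoil it. The fallback sets out from 9 and comes back at 12. The same dilithio species 11 is alkylated by 2,3-dibromopropene, an allylic bromide for which SN2 and SN2' give one product, to the 2-bromoallyl alcohol F2. Excess LDA eliminates HBr to the acetylide, and TMSCl silylates carbon and oxygen to the bis-silyl compound F3. Citric acid in MeOH frees the hydroxyl to give 12.

Step 9 (Ireland–Claisen). Three sites must be enolised and the new bond joins a quaternary to a tertiary carbon, so low conversion or poor facial control at C10 is possible. The fallback sets out from 6 (together with 12) and comes back at 16.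
- Acid 6 is turned into its S-ethyl thioester F4 (EtSH, DCC, DMAP) and reduced to the C20 aldehyde F5 (Et3SiH, Pd on carbon).
- Acid-catalysed condensation of F5 and 12 (PPTS, toluene, water removed) gives the allyl enol ether F6.
- Heating in xylene at 150 °C effects an aliphatic Claisen rearrangement without any base to the C9–C10-linked aldehyde F7, showing the same chirality transfer to C9 and the same anti approach at C10.
- Pinnick oxidation (NaClO2, NaH2PO4, 2-methyl-2-butene) then gives 16, here as a single C4 epimer, which converges in step 10.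

**Further compounds**
F1 | step 4 | half ester of 5 and 12: C20 carboxyl esterified by O-14 of 12, free C19 acid | C1C[C@H](O[Si](C)(C)C(C)(C)C)[C@H](OC(=O)[C@H]2CCC[C@@H](C(=O)O)[C@H]2C(C(=O)OC)C(=O)OC)C(CC#C[Si](C)(C)C)=C1
F2 | step 7 | (1R,6S)-2-(2-bromoprop-2-en-1-yl)-6-[(tert-butyldimethylsilyl)oxy]cyclohex-2-en-1-ol | C1C[C@H](O[Si](C)(C)C(C)(C)C)[C@H](O)C(CC(Br)=C)=C1
F3 | step 7 | O-trimethylsilyl ether of 12 | C1C[C@H](O[Si](C)(C)C(C)(C)C)[C@H](O[Si](C)(C)C)C(CC#C[Si](C)(C)C)=C1
F4 | step 9 | S-ethyl thioester of acid 6 | CCSC(=O)[C@H]1CCC[C@@H](C(=O)OC)[C@H]1C(C(=O)OC)C(=O)OC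
F5 | step 9 | aldehyde from 6 (C20 formyl in place of carboxyl) | O=C[C@H]1CCC[C@@H](C(=O)OC)[C@H]1C(C(=O)OC)C(=O)OC
F6 | step 9 | allyl enol ether of F5 and 12 (C10=C20–O–C14) | C1C[C@H](O[Si](C)(C)C(C)(C)C)[C@H](OC=C2CCC[C@@H](C(=O)OC)[C@H]2C(C(=O)OC)C(=O)OC)C(CC#C[Si](C)(C)C)=C1
F7 | step 9 | rearranged aldehyde: as 16 but formyl at C10 and C4 as in 6 | C[Si](C)(C)C#CCC1=C[C@@H](O[Si](C)(C)C(C)(C)C)CC[C@H]1[C@]2(C=O)CCC[C@@H](C(=O)OC)[C@H]2C(C(=O)OC)C(=O)OC
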